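The flavanone is disconnected at O1–C8a, the aryl–oxygen bond that ties the stereogenic C2 of ring C to aromatic ring A. Because this bond is made by O-arylation, the C2–O bond laid down in an asymmetric aldol stays intact throughout, so C2 cannot invert. One copper-catalysed intramolecular O-arylation closes ring C. It converts an open-chain anti-1,3-diol, brominated at the future C8a and carrying the four ring A methoxy groups, into the 2,4-cis flavan-4-ol. Ring size alone selects the C2 hydroxyl. C4 remains a carbinol until ring C exists, which rules out chalcone formation, and a neutral oxidation then delivers the ketone.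

Key step: step 5

Remark: flavanone atom labels (O1, C2, C3, C4, C4a, C8a) are also used for the matching atoms of the open-chain compounds; (+)-Ipc2BCl is (+)-B-chlorodiisopinocampheylborane made from (−)-α-pinene.

Step 1
Reactants: 1 1,2,3,4-tetramethoxybenzene
Product: 2 1-(2,3,4,5-tetramethoxyphenyl)ethan-1-one
Conditions: Ac2O, Sc(OTf)3 (10 mol %), MeNO2, 50 °C
Reagents that add atoms: acetic anhydride, CC(=O)OC(C)=O
Why: Friedel–Crafts acylation: the two free ring positions of 1 are equivalent and each lies ortho and para to a methoxy group, the first acetyl group deactivates the ring against a second acylation, and catalytic Sc(OTf)3 avoids the ortho-demethylation that stoichiometric AlCl3 or BCl3 would cause.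

Step 2
Reactants: 2 1-(2,3,4,5-tetramethoxyphenyl)ethan-1-one
Product: 3 1-(2-bromo-3,4,5,6-tetramethoxyphenyl)ethan-1-one
Conditions: NBS, MeCN, 0 °C to rt, dark
Reagents that add atoms: N-bromosuccinimide, O=C1CCC(=O)N1Br
Why: Electrophilic aromatic bromination: only one ring C–H remains, it is activated by an ortho and a para methoxy group, and NBS in a polar aprotic solvent without acid or light favours the ionic ring pathway over bromination of the acetyl methyl group.

Step 3
Reactants: 3 1-(2-bromo-3,4,5,6-tetramethoxyphenyl)ethan-1-one; 4 4-methoxybenzaldehyde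
Product: 7 (3S)-1-(2-bromo-3,4,5,6-tetramethoxyphenyl)-3-hydroxy-3-(4-methoxyphenyl)propan-1-one, via Ipc2B enolate 5 (not isolated), via Ipc2B aldolate 6 (not isolated)
Conditions: (+)-Ipc2BCl, Et3N, Et2O, 0 °C; then 4, −78 to −20 °C; then H2O2, MeOH, pH 7 buffer, 0 °C
Reagents that add atoms: (+)-B-chlorodiisopinocampheylborane, ClB([C@H]1C[C@H]2C[C@@H]([C@@H]1C)C2(C)C)[C@H]1C[C@H]2C[C@@H]([C@@H]1C)C2(C)C (supplies the Ipc2B group of 5 and 6, which the work-up removes again)
Why: Paterson-type asymmetric boron aldol: soft enolisation of the methyl ketone gives 5, whose isopinocampheyl ligands steer it onto the Si face of aldehyde 4 in a cyclic six-membered transition state, so the new carbinol (future C2) is set as S, and the buffered peroxide work-up frees 7 from 6 without base that could dehydrate it.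

Step 4
Reactants: 7 (3S)-1-(2-bromo-3,4,5,6-tetramethoxyphenyl)-3-hydroxy-3-(4-methoxyphenyl)propan-1-one
Product: 8 (1S,3S)-1-(2-bromo-3,4,5,6-tetramethoxyphenyl)-3-(4-methoxyphenyl)propane-1,3-diol (anti diol)
Conditions: Me4NBH(OAc)3, MeCN–AcOH (1:1), −30 to 0 °C; aqueous work-up; recrystallisation
Reagents that add atoms: none
Why: Evans–Saksena reduction: the free hydroxyl of 7 displaces an acetate on boron and the hydride then passes intramolecularly to the ketone through a chair-like six-membered transition state, which sets the new carbinol (future C4) 1,3-anti to the existing one, that is (1S,3S), while the reagent is too mild to touch the aryl bromide, and crystallisation of 8 is the point where any minor enantiomer carried over from step 3 should be removed.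

Step 5
Reactants: 8 (1S,3S)-1-(2-bromo-3,4,5,6-tetramethoxyphenyl)-3-(4-methoxyphenyl)propane-1,3-diol
Product: 9 (2S,4S)-5,6,7,8-tetramethoxy-2-(4-methoxyphenyl)chroman-4-ol (2,4-cis flavan-4-ol)
Conditions: CuI (10 mol %), 3,4,7,8-tetramethyl-1,10-phenanthroline (20 mol %), Cs2CO3 (2 equiv), 4 Å molecular sieves, degassed toluene (0.02 M), 110 °C, argon
Reagents that add atoms: none
Why: Cs2CO3 turns the anisyl carbinol (C2–OH) into an alkoxide bound to phenanthroline-ligated monovalent copper, this centre inserts into the neighbouring C8a–Br bond to give a seven-membered trivalent copper metallacycle (Cu, O1, C2, C3, C4, C4a, C8a), and C–O reductive elimination releases 9 and returns the catalyst. The closest known reaction type is the intramolecular Ullmann-type etherification of 3-(2-halophenyl)propan-1-ols to chromans, which is established for secondary benzylic alcohols. Ring C closes as a six-membered ring by exo attack of O1 on C8a, the departing bromide lying outside the new ring. No stereocentre is created, because the C2–O and C4–O bonds are spectators, so (1S,3S) in 8 becomes (2S,4S) in 9, the 2,4-cis isomer with aryl and hydroxyl both pseudo-equatorial, which is why the anti diol is the diastereomer chosen. The step must distinguish two secondary benzylic hydroxyls and favour cyclisation over oligomerisation; geometry secures the first, since the C4 oxygen could reach C8a only through a four-membered ring, and high dilution plus the proximity of O1 to C8a secures the second. With C4 at the alcohol level there are no acidic C3 protons, so hot carbonate cannot trigger β-elimination, and rigorous exclusion of air suppresses copper-mediated oxidation of the carbinols.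

Step 6
Reactants: 9 (2S,4S)-5,6,7,8-tetramethoxy-2-(4-methoxyphenyl)chroman-4-ol
Product: 10 (2S)-5,6,7,8-tetramethoxy-2-(4-methoxyphenyl)chroman-4-one, the target (2S)-5,6,7,8,4'-pentamethoxyflavanone
Conditions: IBX (1.3 equiv), DMSO, 23 °C
Reagents that add atoms: none
Why: Hypervalent-iodine alcohol oxidation: IBX exchanges with the C4 hydroxyl and collapses to the ketone under base-free conditions at room temperature, which avoids both the retro-oxa-Michael ring opening that would racemise C2 and the dehydrogenation to the flavone that hot IBX can cause.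

Compound list
1 | 1,2,3,4-tetramethoxybenzene | COc1ccc(OC)c(OC)c1OC | starting material
2 | 1-(2,3,4,5-tetramethoxyphenyl)ethan-1-one | CC(=O)c1cc(OC)c(OC)c(OC)c1OC | intermediate
3 | 1-(2-bromo-3,4,5,6-tetramethoxyphenyl)ethan-1-one | CC(=O)c1c(Br)c(OC)c(OC)c(OC)c1OC | intermediate
4 | 4-methoxybenzaldehyde | COc1ccc(C=O)cc1 | starting material
5 | diisopinocampheylboron enolate of 3 (Ipc groups from (−)-α-pinene) | C=C(OB([C@H]1C[C@H]2C[C@@H]([C@@H]1C)C2(C)C)[C@H]1C[C@H]2C[C@@H]([C@@H]1C)C2(C)C)c1c(Br)c(OC)c(OC)c(OC)c1OC | intermediate
6 | diisopinocampheylboron aldolate, the O-boryl derivative of 7 | COc1ccc([C@@H](OB([C@H]3C[C@H]4C[C@@H]([C@@H]3C)C4(C)C)[C@H]3C[C@H]4C[C@@H]([C@@H]3C)C4(C)C)CC(=O)c2c(Br)c(OC)c(OC)c(OC)c2OC)cc1 | intermediate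
7 | (3S)-1-(2-bromo-3,4,5,6-tetramethoxyphenyl)-3-hydroxy-3-(4-methoxyphenyl)propan-1-one | COc1ccc([C@@H](O)CC(=O)c2c(Br)c(OC)c(OC)c(OC)c2OC)cc1 | intermediate
8 | (1S,3S)-1-(2-bromo-3,4,5,6-tetramethoxyphenyl)-3-(4-methoxyphenyl)propane-1,3-diol | COc1ccc([C@@H](O)C[C@H](O)c2c(Br)c(OC)c(OC)c(OC)c2OC)cc1 | intermediate
9 | (2S,4S)-5,6,7,8-tetramethoxy-2-(4-methoxyphenyl)chroman-4-ol | COc1ccc([C@@H]2C[C@H](O)c3c(OC)c(OC)c(OC)c(OC)c3O2)cc1 | intermediate
10 | (2S)-5,6,7,8,4'-pentamethoxyflavanone | COc1ccc([C@@H]2CC(=O)c3c(OC)c(OC)c(OC)c(OC)c3O2)cc1 | target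

Total step count: 6. Longest linear sequence: 6 steps (1 to 10).

Steps most likely to fail

Step 5. Insertion of copper into the electron-rich C–Br bond, flanked on both sides, may be slow. Hydrodebromination or oxidation of the carbinols could then overtake ring closure.
- The fallback gives up the aryl–oxygen closure and obtains the same flavan-4-ol by resolution. It sets out from 3 and comes back at 9.
- Copper-catalysed hydroxylation of the bromide, here activated by its ortho acetyl group (CuI, 1,10-phenanthroline, KOH, DMSO–H2O, 100 °C), would give 1-(2-hydroxy-3,4,5,6-tetramethoxyphenyl)ethan-1-one F1.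
- Claisen–Schmidt condensation with 4 (KOH, EtOH) would give (E)-1-(2-hydroxy-3,4,5,6-tetramethoxyphenyl)-3-(4-methoxyphenyl)prop-2-en-1-one F2.
- Oxa-Michael cyclisation (NaOAc, EtOH, reflux) would give racemic 5,6,7,8-tetramethoxy-2-(4-methoxyphenyl)chroman-4-one F3.
- A Noyori–Ikariya transfer hydrogenation run as a kinetic resolution (RuCl[(S,S)-TsDPEN](p-cymene), HCO2H–Et3N, EtOAc, stopped near half conversion) should reduce the (2S) ketone preferentially. In that enantiomer the catalyst preference for a (4S) carbinol and the substrate preference for the cis alcohol coincide, so the product is 9.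
- The slower enantiomer of the ketone is separated, and step 6 follows as written.

Step 3. Facial selectivity may be poor, as is typical of unsubstituted boron enolates. Hydride transfer from an isopinocampheyl group to a carbonyl may also compete.
- The fallback sets the carbinol by catalytic ketone reduction instead of by C–C bond formation. It sets out from 3 and comes back at 7.
- Claisen condensation with methyl 4-methoxybenzoate (NaH, THF, reflux) would give 1-(2-bromo-3,4,5,6-tetramethoxyphenyl)-3-(4-methoxyphenyl)propane-1,3-dione F4.
- Noyori–Ikariya transfer hydrogenation (RuCl[(S,S)-TsDPEN](p-cymene), HCO2H–Et3N, 30 °C) should reduce the accessible anisoyl carbonyl to the (S) alcohol. The ring A carbonyl is shielded by its ortho bromine and ortho methoxy group.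

Step 4. The acetic acid medium may ionise or eliminate the 4-methoxybenzylic hydroxyl, and hydride transfer to the doubly flanked carbonyl may be sluggish.
- The fallback replaces the borohydride by an acid-free intramolecular hydride shift. It sets out from 7 and comes back at 8.
- An Evans–Tishchenko reaction (SmI2 20 mol %, excess acetaldehyde, THF, −10 °C) would give the anti monoester (1S,3S)-3-(2-bromo-3,4,5,6-tetramethoxyphenyl)-3-hydroxy-1-(4-methoxyphenyl)propyl acetate F5.
- Methanolysis at the acyl carbon (K2CO3, MeOH, 0 °C) then frees 8 with both configurations retained.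

Further compounds
F1 | step 5 | 1-(2-hydroxy-3,4,5,6-tetramethoxyphenyl)ethan-1-one | CC(=O)c1c(O)c(OC)c(OC)c(OC)c1OC
F2 | step 5 | (E)-1-(2-hydroxy-3,4,5,6-tetramethoxyphenyl)-3-(4-methoxyphenyl)prop-2-en-1-one | COc1ccc(/C=C/C(=O)c2c(O)c(OC)c(OC)c(OC)c2OC)cc1
F3 | step 5 | racemic 5,6,7,8-tetramethoxy-2-(4-methoxyphenyl)chroman-4-one | COc1ccc(C2CC(=O)c3c(OC)c(OC)c(OC)c(OC)c3O2)cc1
F4 | step 3 | 1-(2-bromo-3,4,5,6-tetramethoxyphenyl)-3-(4-methoxyphenyl)propane-1,3-dione | COc1ccc(C(=O)CC(=O)c2c(Br)c(OC)c(OC)c(OC)c2OC)cc1
F5 | step 4 | (1S,3S)-3-(2-bromo-3,4,5,6-tetramethoxyphenyl)-3-hydroxy-1-(4-methoxyphenyl)propyl acetate | COc1ccc([C@@H](OC(C)=O)C[C@H](O)c2c(Br)c(OC)c(OC)c(OC)c2OC)cc1
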